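**Assumption:** artelasticin has no stereocentre and no stereogenic double bond (each alkene is a prenyl alkene carrying two identical methyl groups), so it is achiral and no stereocontrol is needed; the SMILES is taken as the constitution to be made.

## Retrosynthetic overview

1. Ring C (the 4-pyranone) is the only ring made and it is closed last. The key cut is the O1–C2 bond (ring-A phenol oxygen to C2), made in the same operation that puts the prenyl group on C3. The precursor is the o-hydroxyaryl 1,3-diketone 9 plus 2-methylbut-3-en-2-ol 10.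
2. Diketone 9 comes from C-acylation of the polyanion of diprenyl ketone 3 (ring A) with acid chloride 8 (ring B, phenols masked as silyl ethers so that only a ring-A hydroxyl can close ring C).
3. Ketone 3 comes from 2,4,6-trihydroxyacetophenone 1 by double ring C-prenylation with prenyl bromide 2.
4. Acid chloride 8 comes from 2,4-dihydroxybenzoic acid 4 through the tris-silyl compound 6.
5. Rings A and B are bought as benzene rings; the two silyl ethers are removed in the pot of the ring-closing step.

## Route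

Step 1
Reactants: 1 2,4,6-trihydroxyacetophenone; 2 prenyl bromide (1-bromo-3-methylbut-2-ene)
Product: 3 1-[2,4,6-trihydroxy-3,5-bis(3-methylbut-2-en-1-yl)phenyl]ethan-1-one
Conditions: 2 (2.1 equiv), 10% aq. KOH, 0 °C, 2 h; then 1 M HCl
Reagents that add atoms: prenyl bromide CC(C)=CCBr
Why: C-alkylation of an ambident phloroglucinol-type phenoxide: in water at 0 °C the solvated oxygens leave the two free ring carbons to take the soft allylic bromide, giving the 3,5-diprenyl ketone after re-aromatisation (moderate yield expected, mono-prenyl ketone recyclable); no stereocentre is formed.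

Step 2
Reactants: 4 2,4-dihydroxybenzoic acid; 5 tert-butyl(chloro)dimethylsilane
Product: 6 tert-butyldimethylsilyl 2,4-bis(tert-butyldimethylsilyloxy)benzoate
Conditions: 5 (3.5 equiv), imidazole (7 equiv), DMF, rt to 50 °C, 12 h
Reagents that add atoms: tert-butyl(chloro)dimethylsilane CC(C)(C)[Si](C)(C)Cl
Why: Imidazole-promoted silylation caps both phenols and the carboxylic acid in one operation; warming drives the hydrogen-bonded 2-hydroxyl to completion.

Step 3
Reactants: 6 tert-butyldimethylsilyl 2,4-bis(tert-butyldimethylsilyloxy)benzoate; 7 oxalyl chloride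
Product: 8 2,4-bis(tert-butyldimethylsilyloxy)benzoyl chloride
Conditions: 7 (1.3 equiv), DMF (5 mol %), CH2Cl2, 0 °C to rt, 3 h; evaporate under high vacuum (removes t-BuMe2SiCl), use crude
Reagents that add atoms: oxalyl chloride O=C(Cl)C(=O)Cl
Why: Silyl ester to acid chloride exchange through the Vilsmeier chloroiminium salt runs under neutral conditions, so the two aryl silyl ethers survive and no HCl is generated.

Step 4
Reactants: 3 1-[2,4,6-trihydroxy-3,5-bis(3-methylbut-2-en-1-yl)phenyl]ethan-1-one; 8 2,4-bis(tert-butyldimethylsilyloxy)benzoyl chloride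
Product: 9 1-[2,4-bis(tert-butyldimethylsilyloxy)phenyl]-3-[2,4,6-trihydroxy-3,5-bis(3-methylbut-2-en-1-yl)phenyl]propane-1,3-dione (isolated mainly as its hydrogen-bonded enol)
Conditions: LiN(SiMe3)2 (5.2 equiv), THF, −78 to −10 °C, 2 h; then 8 (1.05 equiv), −78 °C to rt, 4 h; 1 M HCl, 0 °C
Reagents that add atoms: none
Why: Crossed Claisen-type C-acylation of a lithium polyanion: of the three phenoxides and the ketone enolate, the enolate carbon is the most nucleophilic site and takes the acid chloride, while the fifth equivalent of base absorbs the acidic diketone proton; the prenyl groups and silyl ethers are inert to the amide base.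

Step 5
Reactants: 9 1-[2,4-bis(tert-butyldimethylsilyloxy)phenyl]-3-[2,4,6-trihydroxy-3,5-bis(3-methylbut-2-en-1-yl)phenyl]propane-1,3-dione; 10 2-methylbut-3-en-2-ol
Product: 13 artelasticin, via C-prenylated diketone 11 (not isolated), via bis-silyl flavone 12 (not isolated)
Conditions: Pd(PPh3)4 (5 mol %), (PhO)2P(O)OH (15 mol %), 10 (1.5 equiv), 4 Å MS, PhMe, 40 °C then 80 °C; then Bu4NF (3 equiv), THF, 0 °C to rt; AcOH (3 equiv)
Reagents that add atoms: 2-methylbut-3-en-2-ol CC(C)(O)C=C
Why: Proposed new method: a dehydrative prenylation–cyclodehydration cascade run by one zerovalent palladium/phosphoric acid pair on an unprotected triphenolic diketone. The acid assists ionisation of the tertiary allylic alcohol to a cationic 1,1-dimethyl-π-allyl palladium complex, which the diketone enol (the softest and most acidic C–H site) attacks at the unsubstituted terminus to give the linear prenyl group in 11 (its C2 stereocentre forms as a racemate and is erased in the next event). Phenol O-prenylation is reversible under the same catalyst and ipso attack at the fully substituted ring A is slow without phenoxide, so material funnels to 11. Alkylation at C2 breaks the stabilised enol, so a ring-A ortho-hydroxyl adds to the ring-B-side carbonyl and the same acid dehydrates the hemiketal at 80 °C, forming the O1–C2 bond irreversibly as the aromatic pyranone 12; this also stops a second prenylation, and ring B cannot compete because its 2-oxygen is silylated. Fluoride then removes both silyl ethers (known Si–O cleavage). The closest known reactions are the acid-assisted dehydrative Tsuji–Trost allylation of 1,3-dicarbonyl compounds with allylic alcohols and the acid cyclodehydration of Baker–Venkataraman diketones; their merger, the tertiary prenyl donor and the free polyphenol substrate are new.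

## Compound list

1 | 2,4,6-trihydroxyacetophenone | CC(=O)c1c(O)cc(O)cc1O | starting material
2 | prenyl bromide (1-bromo-3-methylbut-2-ene) | CC(C)=CCBr | starting material
3 | 1-[2,4,6-trihydroxy-3,5-bis(3-methylbut-2-en-1-yl)phenyl]ethan-1-one | CC(=O)c1c(O)c(CC=C(C)C)c(O)c(CC=C(C)C)c1O | intermediate
4 | 2,4-dihydroxybenzoic acid | OC(=O)c1ccc(O)cc1O | starting material
5 | tert-butyl(chloro)dimethylsilane | CC(C)(C)[Si](C)(C)Cl | starting material
6 | tert-butyldimethylsilyl 2,4-bis(tert-butyldimethylsilyloxy)benzoate | CC(C)(C)[Si](C)(C)OC(=O)c1ccc(O[Si](C)(C)C(C)(C)C)cc1O[Si](C)(C)C(C)(C)C | intermediate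
7 | oxalyl chloride | O=C(Cl)C(=O)Cl | starting material
8 | 2,4-bis(tert-butyldimethylsilyloxy)benzoyl chloride | O=C(Cl)c1ccc(O[Si](C)(C)C(C)(C)C)cc1O[Si](C)(C)C(C)(C)C | intermediate
9 | 1-[2,4-bis(tert-butyldimethylsilyloxy)phenyl]-3-[2,4,6-trihydroxy-3,5-bis(3-methylbut-2-en-1-yl)phenyl]propane-1,3-dione | CC(C)=CCc1c(O)c(CC=C(C)C)c(O)c(C(=O)CC(=O)c2ccc(O[Si](C)(C)C(C)(C)C)cc2O[Si](C)(C)C(C)(C)C)c1O | intermediate
10 | 2-methylbut-3-en-2-ol | CC(C)(O)C=C | starting material
11 | 1-[2,4-bis(tert-butyldimethylsilyloxy)phenyl]-2-(3-methylbut-2-en-1-yl)-3-[2,4,6-trihydroxy-3,5-bis(3-methylbut-2-en-1-yl)phenyl]propane-1,3-dione (racemic at C2, in equilibrium with its cyclic hemiketal) | CC(C)=CCc1c(O)c(CC=C(C)C)c(O)c(C(=O)C(CC=C(C)C)C(=O)c2ccc(O[Si](C)(C)C(C)(C)C)cc2O[Si](C)(C)C(C)(C)C)c1O | intermediate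
12 | 2-[2,4-bis(tert-butyldimethylsilyloxy)phenyl]-5,7-dihydroxy-3,6,8-tris(3-methylbut-2-en-1-yl)-4H-chromen-4-one | CC(C)=CCc1c(O)c(CC=C(C)C)c2oc(-c3ccc(O[Si](C)(C)C(C)(C)C)cc3O[Si](C)(C)C(C)(C)C)c(CC=C(C)C)c(=O)c2c1O | intermediate
13 | artelasticin, 2-(2,4-dihydroxyphenyl)-5,7-dihydroxy-3,6,8-tris(3-methylbut-2-en-1-yl)-4H-chromen-4-one | CC(C)=CCc1c(O)c(CC=C(C)C)c2oc(-c3ccc(O)cc3O)c(CC=C(C)C)c(=O)c2c1O | target

## Step count and risk

Total steps: 5. Longest linear sequence: 4 (steps 2, 3, 4, 5 from compound 4; the ring-A branch is 3 steps).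

**Step 5 (the proposed new cascade).** Possible failures are prenylation on ring A (oxygen or ipso carbon), incomplete cyclodehydration, or acid-induced chroman formation from an ortho-prenyl phenol. The fallback uses known chemistry and brings the future 3-prenyl group in on the ketone before the diketone is made. It sets out from 3: the tetra-anion (LiN(SiMe3)2, 4.2 equiv, THF, −78 to 0 °C) is alkylated at the enolate carbon with 2 (1.0 equiv, −78 °C) to give 5-methyl-1-[2,4,6-trihydroxy-3,5-bis(3-methylbut-2-en-1-yl)phenyl]hex-4-en-1-one F1. The polyanion of F1 is acylated with 8 under the conditions of step 4, and the fallback comes back to the route at 11, which is isolated here. Compound 11 is then cyclodehydrated by conventional acid catalysis (p-TsOH, 5 mol %, toluene, 50 °C) to 12 and desilylated with Bu4NF as in the closing stage of step 5 to give 13.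

**Step 4 (polyanion acylation).** Possible failures are O-acylation, sluggish reaction of the hindered diprenyl polyanion with the ortho-silyloxy acid chloride, or silyl migration. The fallback is a classical Baker–Venkataraman sequence and sets out from 3. Silylation (5, 2.1 equiv, imidazole, DMF) leaves one hydrogen-bonded ortho-hydroxyl free and gives 1-[2-hydroxy-4,6-bis(tert-butyldimethylsilyloxy)-3,5-bis(3-methylbut-2-en-1-yl)phenyl]ethan-1-one F2. O-Acylation of that hydroxyl with 8 (Et3N, DMAP, CH2Cl2) gives 2-acetyl-3,5-bis(tert-butyldimethylsilyloxy)-4,6-bis(3-methylbut-2-en-1-yl)phenyl 2,4-bis(tert-butyldimethylsilyloxy)benzoate F3. Base-induced O-to-C acyl transfer (KOt-Bu, THF, −20 °C) gives 1-[2,4-bis(tert-butyldimethylsilyloxy)phenyl]-3-[2-hydroxy-4,6-bis(tert-butyldimethylsilyloxy)-3,5-bis(3-methylbut-2-en-1-yl)phenyl]propane-1,3-dione F4. F4 is put through the conditions of step 5 with 10; the in-flask compounds are its 2-(3-methylbut-2-en-1-yl) derivative F5 and 5,7-bis(tert-butyldimethylsilyloxy)-2-[2,4-bis(tert-butyldimethylsilyloxy)phenyl]-3,6,8-tris(3-methylbut-2-en-1-yl)-4H-chromen-4-one F6. Bu4NF (5 equiv) then removes all four silyl groups, and the fallback comes back to the route at 13.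

**Step 1 (double C-prenylation).** Possible failures are O-alkylation, mono-alkylation and geminal over-alkylation, which lower the yield. The fallback separates C–O bond formation from C–C bond formation and sets out from 1. O-Alkylation (2, 2.2 equiv, K2CO3, acetone, reflux) gives 1-[2-hydroxy-4,6-bis(3-methylbut-2-en-1-yloxy)phenyl]ethan-1-one F7. A magnesium silicate (MgSiO3, Florisil) promoted 1,3-shift of both prenyl groups from oxygen to the adjacent ring carbons (toluene, 80 °C) then brings the fallback back to the route at 3.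

## Further compounds

F1 | step 5 | 5-methyl-1-[2,4,6-trihydroxy-3,5-bis(3-methylbut-2-en-1-yl)phenyl]hex-4-en-1-one | CC(C)=CCCC(=O)c1c(O)c(CC=C(C)C)c(O)c(CC=C(C)C)c1O
F2 | step 4 | 1-[2-hydroxy-4,6-bis(tert-butyldimethylsilyloxy)-3,5-bis(3-methylbut-2-en-1-yl)phenyl]ethan-1-one | CC(=O)c1c(O)c(CC=C(C)C)c(O[Si](C)(C)C(C)(C)C)c(CC=C(C)C)c1O[Si](C)(C)C(C)(C)C
F3 | step 4 | 2-acetyl-3,5-bis(tert-butyldimethylsilyloxy)-4,6-bis(3-methylbut-2-en-1-yl)phenyl 2,4-bis(tert-butyldimethylsilyloxy)benzoate | CC(=O)c1c(OC(=O)c2ccc(O[Si](C)(C)C(C)(C)C)cc2O[Si](C)(C)C(C)(C)C)c(CC=C(C)C)c(O[Si](C)(C)C(C)(C)C)c(CC=C(C)C)c1O[Si](C)(C)C(C)(C)C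
F4 | step 4 | 1-[2,4-bis(tert-butyldimethylsilyloxy)phenyl]-3-[2-hydroxy-4,6-bis(tert-butyldimethylsilyloxy)-3,5-bis(3-methylbut-2-en-1-yl)phenyl]propane-1,3-dione | CC(C)=CCc1c(O)c(C(=O)CC(=O)c2ccc(O[Si](C)(C)C(C)(C)C)cc2O[Si](C)(C)C(C)(C)C)c(O[Si](C)(C)C(C)(C)C)c(CC=C(C)C)c1O[Si](C)(C)C(C)(C)C
F5 | step 4 | 1-[2,4-bis(tert-butyldimethylsilyloxy)phenyl]-3-[2-hydroxy-4,6-bis(tert-butyldimethylsilyloxy)-3,5-bis(3-methylbut-2-en-1-yl)phenyl]-2-(3-methylbut-2-en-1-yl)propane-1,3-dione | CC(C)=CCc1c(O)c(C(=O)C(CC=C(C)C)C(=O)c2ccc(O[Si](C)(C)C(C)(C)C)cc2O[Si](C)(C)C(C)(C)C)c(O[Si](C)(C)C(C)(C)C)c(CC=C(C)C)c1O[Si](C)(C)C(C)(C)C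
F6 | step 4 | 5,7-bis(tert-butyldimethylsilyloxy)-2-[2,4-bis(tert-butyldimethylsilyloxy)phenyl]-3,6,8-tris(3-methylbut-2-en-1-yl)-4H-chromen-4-one | CC(C)=CCc1c(O[Si](C)(C)C(C)(C)C)c(CC=C(C)C)c2oc(-c3ccc(O[Si](C)(C)C(C)(C)C)cc3O[Si](C)(C)C(C)(C)C)c(CC=C(C)C)c(=O)c2c1O[Si](C)(C)C(C)(C)C
F7 | step 1 | 1-[2-hydroxy-4,6-bis(3-methylbut-2-en-1-yloxy)phenyl]ethan-1-one | CC(=O)c1c(O)cc(OCC=C(C)C)cc1OCC=C(C)C
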